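At late times both earlier flasks stand still. Delta holds target near 36.8% from 4.00 min on, and alpha holds it near 60.8% from 3.00 min on. Starting material reads 0% and 0% at 15.0 min. So I read the end value as a matter of shares.

| flask | starting material | reagent | remark | time |
|---|---|---|---|---|
| delta | 0.50 mM | 1.3 equiv | run made earlier |  |
| alpha | 0.50 mM | 3 equiv | run made earlier |  |
| violet | 0.50 mM | 1.10 equiv |  | 15 min |
| amber | 0.50 mM | 1.70 equiv |  | 15 min |
| red | 0.50 mM | 2.50 equiv |  | 15 min |

| run | time / min | target / % | starting material / % |
|---|---|---|---|
| delta | 4.00 | 37.6 | 0.3 |
| delta | 8.00 | 36.0 | 1.9 |
| delta | 12.0 | 36.0 | 2.0 |
| delta | 15.0 | 37.6 | 0 |
| alpha | 1.33 | 47.3 | 0.2 |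
| alpha | 3.00 | 60.9 | 0 |
| alpha | 6.00 | 60.7 | 0 |
| alpha | 15.0 | 60.9 | 0 |

(standard deviation of a reading: 1 percentage point)

1. which of the two there is more of at the end, violet (target / side product B)
2. which of the two there is more of at the end, amber (target / side product B)
3. which of the two there is more of at the end, red (target / side product B)
4. how much target is there at the end, in percent of the starting material charged: violet
5. how much target is there at the end, in percent of the starting material charged: amber
6. how much target is there at the end, in percent of the starting material charged: red

- what was read earlier has a scatter of 1 percentage point, one standard deviation
- candidate steps: starting material -> side product A; starting material + reagent -> intermediate A; reagent + intermediate B -> side product B; intermediate A -> target; starting material -> intermediate B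

Starting material leaves by two roads. With reagent it goes on to target, at a rate proportional to the reagent level b in equivalents, pseudo-first-order at any moment. Without reagent it goes to side product A or intermediate B, at a rate free of b. So target's share at a moment is b/(b+K). At a fixed starting concentration K is constant, and in equivalents it scales inversely with that concentration.

This comparison drifts as reagent is used, so I take the mean level over a run: the charge minus half of what is used. Each unit of target costs one equivalent. A share s of the non-target, the part ending as side product B, costs one too.

I get K two ways, one from each run, as mean level times non-target over target. If none of the non-target costs reagent, alpha gives 1.74 equiv and delta 1.92 equiv. If the whole of it does, alpha gives 1.61 equiv and delta 1.37 equiv. The two ways part, and delta is the one that cheats: it swings further than alpha, so alpha holds K and delta reads s. As readings, with the scatter of the runs in them, they meet at s = 0.434 and K = 1.68 equiv. This K is the even level, the reagent level at which the two roads run equally fast.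

Putting the mean level back into the share, I commit to target at 32.0% in violet, 44.7% in amber and 55.8% in red. My reckoning puts side product B in violet at 29.5%. The two tie at s = 0.471, which is more than my reading, so I call target there, with little weight. In amber and red I call target too.

The forecast names target, target and target for violet, amber and red, with 32%, 45% and 56% target, and it adds: “Violet is the least certain comparison”.

    starting material → side product A (k = 0.0119 s⁻¹)
    starting material + reagent → intermediate A (k = 35.6 L mol⁻¹ s⁻¹)
    reagent + intermediate B → side product B (k = 581 L mol⁻¹ s⁻¹)
    intermediate A → target (k = 0.0217 s⁻¹)
    starting material → intermediate B (k = 0.0175 s⁻¹)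

Violet gives 31.1% target against 41.0% side product B. Amber gives 44.2% target against 33.2% side product B, and red gives 55.8% against 26.3%. Violet keeps 34.5% of its own reagent charge. A further flask like amber holds 1.2 mM of starting material, which takes K down to 0.700 equiv. It keeps 50% of its reagent, so its mean level is 1.27 equiv and the share is 64.5%. Its target stands at 64.4%.

(The data were computed from invented constants; scatter was added.)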